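## Retrosynthetic overview

- **Numbering.** The ring is C1 (CMeCl), C2 (CH2), C3 (quaternary, carrying Me and the C7=C8 bromovinyl arm), C4 (CHBr), C5 (CH2) and C6 (CHCl). The three ring halogens and the arm lie on one face; both methyl groups lie on the other.
- **Feature.** The plan rests on the vicinal C3/C4 pair of the single cyclohexane ring, where Br on C4 is cis to C7 on C3. These two atoms are treated as the alkene carbons of an (E)-β-boryl methacrolein, with boron occupying the opposite face until it is exchanged for bromine with inversion.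
- **Endgame.** The cis C1–Cl/C6–Cl pair comes from a C1–C6 epoxide on the face of the C3 methyl group (double inversion), and that from the C1=C6 alkene. C4–Br comes from C4–B (inversion). C7=C8–Br comes from the C7 aldehyde (Takai olefination).
- **Key disconnection.** C2–C3 and C4–C5 are formed by a catalytic enantioselective [4+2] cycloaddition with 2-methyl-3-silyloxybutadiene. This is the only ring-forming event, and the silyl enol ether it leaves marks C1=C6.
- **Ordering.** The enol ether is converted to the alkene (triflate, then Pd/formate) before the bromovinyl arm is built, because zerovalent palladium would also insert into an alkenyl bromide.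

Key step: step 4

Assumption: the sense of induction follows the accepted binding model for 2-substituted enals on this catalyst family (formyl C–H···O contact, s-trans enal, one phenyl covering the C3 Si face); if the boryl enal binds differently, the catalyst from (R)-α,α-diphenylprolinol is used and nothing else changes.

## Route

Step 1
Reactants: 1 methacrolein
Product: 3 (E)-3-bromo-2-methylprop-2-enal, via 2,3-dibromo-2-methylpropanal 2 (not isolated)
Conditions: Br2 (1.0 equiv), CH2Cl2, −78 → 0 °C; then Et3N (1.2 equiv), 0 °C → rt
Reagents that add atoms: bromine, BrBr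
Why: Electrophilic bromine addition to the alkene followed by amine-induced E2 dehydrobromination (the tertiary C2 bromide leaves with a proton of the more acidic CH2Br group) restores conjugation, reversible conjugate addition–elimination funnels the bromoenal to the more stable E isomer, and the racemic stereocentre of 2 is erased.

Step 2
Reactants: 3 (E)-3-bromo-2-methylprop-2-enal; 4 bis(pinacolato)diboron
Product: 5 (E)-2-methyl-3-(4,4,5,5-tetramethyl-1,3,2-dioxaborolan-2-yl)prop-2-enal
Conditions: PdCl2(dppf) (3 mol %), KOAc (3 equiv), 1,4-dioxane, 80 °C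
Reagents that add atoms: none
Why: In this Miyaura borylation, oxidative addition of zerovalent palladium to the alkenyl C–Br bond, acetate-assisted transmetalation and reductive elimination all retain the alkene geometry, and the weak, poorly nucleophilic base KOAc spares the aldehyde and suppresses Suzuki homocoupling.

Step 3
Reactants: 6 3-methylbut-3-en-2-one
Product: 7 2-methyl-3-(triisopropylsilyloxy)buta-1,3-diene
Conditions: iPr3SiOTf (1.05 equiv), Et3N (1.5 equiv), CH2Cl2, 0 °C → rt
Reagents that add atoms: triisopropylsilyl trifluoromethanesulfonate, CC(C)[Si](OS(=O)(=O)C(F)(F)F)(C(C)C)C(C)C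
Why: Soft enolisation and O-silylation of a methyl ketone should give a single 2-silyloxydiene, because the only enolisable protons are those of the acetyl CH3.

Step 4
Reactants: 5 (E)-2-methyl-3-(4,4,5,5-tetramethyl-1,3,2-dioxaborolan-2-yl)prop-2-enal; 7 2-methyl-3-(triisopropylsilyloxy)buta-1,3-diene
Product: 8 (1R,6R)-1,3-dimethyl-6-(4,4,5,5-tetramethyl-1,3,2-dioxaborolan-2-yl)-4-(triisopropylsilyloxy)cyclohex-3-ene-1-carbaldehyde (boron trans to formyl)
Conditions: (S)-oxazaborolidinium bis(triflyl)imide (20 mol %; oxazaborolidine preformed from (S)-α,α-diphenylprolinol and o-tolylboronic acid in toluene with azeotropic drying, then HNTf2, 0.9 equiv per oxazaborolidine, CH2Cl2, −25 °C), 7 (2 equiv), CH2Cl2, −78 → −40 °C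
Reagents that add atoms: none
Why: The cationic boron binds the formyl oxygen of 5 on the side of the formyl hydrogen, which leans on the ring oxygen of the catalyst, so the enal LUMO is lowered and 7 adds in a concerted but asynchronous normal-demand Diels–Alder reaction in which C4–C5 bonding runs ahead of C2–C3 bonding. The nearest known reactions are oxazaborolidinium-catalysed cycloadditions of 2-(triisopropylsilyloxy)dienes to methacrolein-type enals and cycloadditions of β-boryl acrylic dienophiles, so this is a new pairing inside a known reaction class. The only ring of the target, the six-membered carbocycle, is closed here in intermolecular [4+2] mode, with both σ-bonds forming suprafacially on each partner. The relative configuration of C3 and C4 copies the E geometry of 5 (boron trans to formyl, cis to the C3 methyl), while the absolute configuration comes from the catalyst, whose phenyl group beside the bound s-trans enal covers the C3 Si face so that the diene bonds to the C3 Re face; endo or exo orientation has no consequence because both diene termini are CH2 groups. The step needs the orientation that puts C6–O para to C3 and the diene methyl on C1, and the silyloxy donor secures it by making its own CH2 terminus (C5) the most nucleophilic carbon and pairing it with the electrophilic β-carbon C4, overriding the weaker opposite bias of the methyl group. Cycloaddition must also win over open-chain Mukaiyama aldol or Michael addition and over diene desilylation, which the bulky iPr3Si group and the slight deficit of HNTf2 are meant to ensure.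

Step 5
Reactants: 8 (1R,6R)-1,3-dimethyl-6-(4,4,5,5-tetramethyl-1,3,2-dioxaborolan-2-yl)-4-(triisopropylsilyloxy)cyclohex-3-ene-1-carbaldehyde
Product: 10 (4R,5R)-4-formyl-2,4-dimethyl-5-(4,4,5,5-tetramethyl-1,3,2-dioxaborolan-2-yl)cyclohex-1-en-1-yl trifluoromethanesulfonate, via caesium enolate 9 (not isolated)
Conditions: CsF (4 equiv), PhNTf2 (1.5 equiv), DME, rt
Reagents that add atoms: N-phenylbis(trifluoromethanesulfonimide), O=S(=O)(N(c1ccccc1)S(=O)(=O)C(F)(F)F)C(F)(F)F; caesium fluoride (caesium in 9 only), [Cs+].[F-]
Why: In this fluoride-triggered desilylative triflation of a silyl enol ether, CsF cleaves the Si–O bond to release the C1=C6 enolate 9 regiospecifically, and the PhNTf2 already present sulfonylates oxygen before proton transfer, aldol addition to the non-enolisable neopentyl aldehyde or retro-Michael opening can intervene, leaving C3 and C4 untouched.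

Step 6
Reactants: 10 (4R,5R)-4-formyl-2,4-dimethyl-5-(4,4,5,5-tetramethyl-1,3,2-dioxaborolan-2-yl)cyclohex-1-en-1-yl trifluoromethanesulfonate
Product: 11 (1R,6R)-1,3-dimethyl-6-(4,4,5,5-tetramethyl-1,3,2-dioxaborolan-2-yl)cyclohex-3-ene-1-carbaldehyde
Conditions: Pd(OAc)2 (5 mol %), PPh3 (10 mol %), HCO2H (2 equiv), n-Bu3N (3 equiv), DMF, 60 °C
Reagents that add atoms: none
Why: Palladium-catalysed formate reduction of an enol triflate (oxidative addition of zerovalent palladium, formate exchange, decarboxylation to Pd–H, reductive elimination) replaces OTf by H without moving the alkene, and it is placed here because the aldehyde and the secondary alkyl boronate are inert whereas a later alkenyl bromide would compete for the catalyst.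

Step 7
Reactants: 11 (1R,6R)-1,3-dimethyl-6-(4,4,5,5-tetramethyl-1,3,2-dioxaborolan-2-yl)cyclohex-3-ene-1-carbaldehyde
Product: 12 2-{(1R,6R)-6-[(E)-2-bromoethenyl]-4,6-dimethylcyclohex-3-en-1-yl}-4,4,5,5-tetramethyl-1,3,2-dioxaborolane
Conditions: CrBr2 (6 equiv), CHBr3 (2 equiv), THF, 0 → 50 °C
Reagents that add atoms: bromoform, BrC(Br)Br
Why: In the Takai olefination the geminal dichromium species from CHBr3 and divalent chromium adds to the aldehyde and eliminates to the E alkene (a preference reinforced by quaternary C3), the bromide salt is used instead of CrCl2 so that no chlorovinyl product can arise by halide exchange, and the boronate and the ring alkene are inert.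

Step 8
Reactants: 12 2-{(1R,6R)-6-[(E)-2-bromoethenyl]-4,6-dimethylcyclohex-3-en-1-yl}-4,4,5,5-tetramethyl-1,3,2-dioxaborolane
Product: 14 (4S,5S)-4-bromo-5-[(E)-2-bromoethenyl]-1,5-dimethylcyclohex-1-ene, via lithium aryl boronate complex 13 (not isolated)
Conditions: 3,5-(CF3)2C6H3Br (1.3 equiv), n-BuLi (1.25 equiv), THF, −78 °C; add 12, −78 °C; then NBS (1.3 equiv), THF, −78 → 0 °C
Reagents that add atoms: N-bromosuccinimide, O=C1CCC(=O)N1Br; 3,5-bis(trifluoromethyl)phenyllithium (aryl group and lithium in 13 only), [Li]c1cc(cc(c1)C(F)(F)F)C(F)(F)F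
Why: In this stereoinvertive bromodeboronation of a secondary boronic ester, the stabilised aryllithium (too weak to exchange with the alkenyl bromide) adds to boron to give 13, whose C4–B bond attacks NBS through its rear lobe (SE2 with inversion) so that bromine arrives cis to C7 and C4 becomes S, while the CF3 groups block aryl bromination and electron transfer and the anionic complex outruns the neutral C1=C6 alkene for NBS.

Step 9
Reactants: 14 (4S,5S)-4-bromo-5-[(E)-2-bromoethenyl]-1,5-dimethylcyclohex-1-ene
Product: 15 (1R,3S,4S,6S)-4-bromo-3-[(E)-2-bromoethenyl]-1,3-dimethyl-7-oxabicyclo[4.1.0]heptane (oxygen cis to the C3 methyl and trans to Br and the arm)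
Conditions: mCPBA (1.05 equiv), CH2Cl2, −20 → 0 °C
Reagents that add atoms: 3-chloroperoxybenzoic acid, OOC(=O)c1cccc(Cl)c1
Why: In the Prilezhaev epoxidation the electrophilic peracid selects the electron-rich trisubstituted C1=C6 alkene over the bromine-deactivated C7=C8 alkene and should approach the face opposite the arm and C4–Br, because in the half-chair with the arm axial and bromine equatorial that face carries only an axial hydrogen, which sets C1 (R) and C6 (S).

Step 10
Reactants: 15 (1R,3S,4S,6S)-4-bromo-3-[(E)-2-bromoethenyl]-1,3-dimethyl-7-oxabicyclo[4.1.0]heptane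
Product: 17 (1S,2S,4R,5S)-2-bromo-1-[(E)-2-bromoethenyl]-4,5-dichloro-1,5-dimethylcyclohexane (target), via alkoxyphosphonium chloride 16 (not isolated)
Conditions: Ph3PCl2 (1.5 equiv), toluene, 0 °C then 80 °C
Reagents that add atoms: dichlorotriphenylphosphorane, ClP(Cl)(c1ccccc1)(c1ccccc1)c1ccccc1
Why: In this Appel-type deoxydichlorination of an epoxide, P–O bonding activates the oxygen, chloride opens the C1–O bond at the cation-stabilising tertiary carbon from the opposite face (trans-diaxial opening) to give 16, and a second chloride displaces Ph3P=O from secondary C6 by SN2, so both carbons are inverted and the two chlorines end cis to each other and to Br and the arm (C1 S, C6 R in the ring numbering).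

## Compound list

1 | methacrolein | C=C(C)C=O | starting material
2 | 2,3-dibromo-2-methylpropanal (racemic) | O=CC(C)(Br)CBr | intermediate
3 | (E)-3-bromo-2-methylprop-2-enal | O=C/C(C)=C/Br | intermediate
4 | bis(pinacolato)diboron | CC1(C)OB(OC1(C)C)B1OC(C)(C)C(C)(C)O1 | starting material
5 | (E)-2-methyl-3-(4,4,5,5-tetramethyl-1,3,2-dioxaborolan-2-yl)prop-2-enal | O=C/C(C)=C/B1OC(C)(C)C(C)(C)O1 | intermediate
6 | 3-methylbut-3-en-2-one | CC(=O)C(C)=C | starting material
7 | 2-methyl-3-(triisopropylsilyloxy)buta-1,3-diene | C=C(C)C(=C)O[Si](C(C)C)(C(C)C)C(C)C | intermediate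
8 | (1R,6R)-1,3-dimethyl-6-(4,4,5,5-tetramethyl-1,3,2-dioxaborolan-2-yl)-4-(triisopropylsilyloxy)cyclohex-3-ene-1-carbaldehyde | O=C[C@]1(C)CC(C)=C(O[Si](C(C)C)(C(C)C)C(C)C)C[C@H]1B2OC(C)(C)C(C)(C)O2 | intermediate
9 | caesium (4R,5R)-4-formyl-2,4-dimethyl-5-(4,4,5,5-tetramethyl-1,3,2-dioxaborolan-2-yl)cyclohex-1-en-1-olate | [Cs+].O=C[C@]1(C)CC(C)=C([O-])C[C@H]1B2OC(C)(C)C(C)(C)O2 | intermediate
10 | (4R,5R)-4-formyl-2,4-dimethyl-5-(4,4,5,5-tetramethyl-1,3,2-dioxaborolan-2-yl)cyclohex-1-en-1-yl trifluoromethanesulfonate | O=C[C@]1(C)CC(C)=C(OS(=O)(=O)C(F)(F)F)C[C@H]1B2OC(C)(C)C(C)(C)O2 | intermediate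
11 | (1R,6R)-1,3-dimethyl-6-(4,4,5,5-tetramethyl-1,3,2-dioxaborolan-2-yl)cyclohex-3-ene-1-carbaldehyde | O=C[C@]1(C)CC(C)=CC[C@H]1B2OC(C)(C)C(C)(C)O2 | intermediate
12 | 2-{(1R,6R)-6-[(E)-2-bromoethenyl]-4,6-dimethylcyclohex-3-en-1-yl}-4,4,5,5-tetramethyl-1,3,2-dioxaborolane | Br/C=C/[C@]1(C)CC(C)=CC[C@H]1B2OC(C)(C)C(C)(C)O2 | intermediate
13 | lithium 3,5-bis(trifluoromethyl)phenyl boronate complex of 12 (carbon configuration unchanged) | [Li+].Br/C=C/[C@]1(C)CC(C)=CC[C@H]1[B-]2(c3cc(cc(c3)C(F)(F)F)C(F)(F)F)OC(C)(C)C(C)(C)O2 | intermediate
14 | (4S,5S)-4-bromo-5-[(E)-2-bromoethenyl]-1,5-dimethylcyclohex-1-ene | Br/C=C/[C@]1(C)CC(C)=CC[C@@H]1Br | intermediate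
15 | (1R,3S,4S,6S)-4-bromo-3-[(E)-2-bromoethenyl]-1,3-dimethyl-7-oxabicyclo[4.1.0]heptane | C[C@@]12C[C@@](C)(/C=C/Br)[C@@H](Br)C[C@@H]1O2 | intermediate
16 | {(1S,2S,4S,5S)-5-bromo-4-[(E)-2-bromoethenyl]-2-chloro-2,4-dimethylcyclohexyl}oxytriphenylphosphonium chloride | [Cl-].C[C@]1(Cl)C[C@@](C)(/C=C/Br)[C@@H](Br)C[C@@H]1O[P+](c2ccccc2)(c2ccccc2)c2ccccc2 | intermediate
17 | (1S,2S,4R,5S)-2-bromo-1-[(E)-2-bromoethenyl]-4,5-dichloro-1,5-dimethylcyclohexane | C[C@]1(Cl)C[C@@](C)(/C=C/Br)[C@@H](Br)C[C@H]1Cl | target

## Step count and risks

Total step count: 10. Longest linear sequence: 9 steps (1, 2, 4, 5, 6, 7, 8, 9, 10).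

**Step 4.**
- The trisubstituted enal, encumbered at its β-carbon by the boronate, may react slowly.
- Acid-induced desilylation of the diene, open-chain Mukaiyama-type addition, or an achiral silyl triflimide background reaction could then erode conversion and face selectivity.
- The fallback sets out from 5 and 7. It gives up catalyst control and activates the enal with a full equivalent of the achiral Lewis acid Me2AlCl (CH2Cl2, −78 → −20 °C).
- This should deliver 8 together with its mirror image, the (1S,6S)-adduct F1.
- The two enantiomers are separated by preparative chromatography on a chiral stationary phase, and the route is rejoined at 8.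

**Step 8.**
- Complexation at a boron flanked by quaternary C3 may be incomplete.
- Stereospecificity may be lost through an electron-transfer (radical) bromination.
- NBS may attack the C1=C6 alkene.
- The fallback sets out from 12. The C–B bond is oxidised with retention (NaBO3·4H2O, THF/H2O, rt) to (1R,6S)-6-[(E)-2-bromoethenyl]-4,6-dimethylcyclohex-3-en-1-ol F2.
- The hydroxyl group of this alcohol is then replaced by bromide with inversion in an Appel reaction (Ph3P, CBr4, CH2Cl2, 0 °C → rt), returning to the route at 14.
- This accepts a slow SN2 reaction at a neopentyl-type carbinol in exchange for fully established chemistry.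

**Step 10.**
- At the temperature the phosphorane requires, tertiary C1 may ionise and lose its inversion.
- The C6 alkoxyphosphonium group may be lost by E2 elimination toward C5.
- The C1 chlorine may participate as a chloronium ion and cause retention at C6.
- The fallback sets out from 15 and separates the two C–Cl bond formations.
- Anhydrous HCl (Et2O/CH2Cl2, −78 °C) opens the epoxide at C1 to the trans chlorohydrin (1S,2S,4S,5S)-5-bromo-4-[(E)-2-bromoethenyl]-2-chloro-2,4-dimethylcyclohexan-1-ol F3.
- ClCH2SO2Cl and pyridine (0 °C) convert it into the corresponding chloromethanesulfonate F4.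
- LiCl in DMF (rt → 40 °C) displaces this much better leaving group by SN2 at low temperature, arriving at 17.

## Further compounds

F1 | step 4 | (1S,6S)-1,3-dimethyl-6-(4,4,5,5-tetramethyl-1,3,2-dioxaborolan-2-yl)-4-(triisopropylsilyloxy)cyclohex-3-ene-1-carbaldehyde | O=C[C@@]1(C)CC(C)=C(O[Si](C(C)C)(C(C)C)C(C)C)C[C@@H]1B2OC(C)(C)C(C)(C)O2
F2 | step 8 | (1R,6S)-6-[(E)-2-bromoethenyl]-4,6-dimethylcyclohex-3-en-1-ol | Br/C=C/[C@]1(C)CC(C)=CC[C@H]1O
F3 | step 10 | (1S,2S,4S,5S)-5-bromo-4-[(E)-2-bromoethenyl]-2-chloro-2,4-dimethylcyclohexan-1-ol | C[C@]1(Cl)C[C@@](C)(/C=C/Br)[C@@H](Br)C[C@@H]1O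
F4 | step 10 | (1S,2S,4S,5S)-5-bromo-4-[(E)-2-bromoethenyl]-2-chloro-2,4-dimethylcyclohexyl chloromethanesulfonate | C[C@]1(Cl)C[C@@](C)(/C=C/Br)[C@@H](Br)C[C@@H]1OS(=O)(=O)CCl
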